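## Structural features

The target is a linear trimer of 8-methoxynaphthalen-1-ol: unit A is bonded through C2 to C2' of the central unit B, and unit B through C4' to C4'' of unit C, so unit B is substituted ortho and para to its hydroxyl, unit A only ortho and unit C only para. There is no stereocentre and neither biaryl axis carries a stereodescriptor; the C2–C2' axis is flanked only by two oxygen substituents and the C4'–C4'' axis is of the 1,1'-binaphthyl type, so both are treated as freely equilibrating. Every unit holds a phenolic OH hydrogen-bonded to a peri methoxy group; the free naphthols are electron-rich and prone to oxidation and further phenolic coupling, and the peri methyl ethers are open to chelation-assisted cleavage by boron or aluminium halides, so the last steps must be neutral and non-oxidising. The difficulty is regiochemical: three nearly identical rings must be joined at three different positions, and units B and C form a 4,4'-linked pair whose two halves are chemically equivalent until one of them is marked. The C2–C2' bond also lies between two oxygen-bearing carbons, the least favourable place for an aryl–aryl cross-coupling. The key step exploits the position of C1 in unit A: it carries the hydroxyl and sits between C8a of the methoxy-bearing ring and the aryl-bearing C2, so C1 can be the former carbonyl carbon of a 2-methoxybenzamide, with C2, C3 and C4 the three carbons of an allyl chain attached at the future C4a. Closing the ring C1–C2–C3–C4–C4a–C8a by acylation of the allyl anion at its aryl-bearing end builds the phenol ring of unit A with the C2–C2' link already in place as an alkene–arene bond.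

## Logic of the disconnections

18 back to 17: the two O–CH2Ph bonds on units B and C are cut. Free naphthols there would consume base and invite oxidation during the assembly, and benzyl ethers come off by neutral hydrogenolysis that leaves the peri methyl ethers alone. The demand is that 17 holds nothing else that is reduced, which is met because the alkene is consumed one step earlier.

17 back to 14 (through 16 and 15): the C1–C2 bond of unit A is cut, which opens the phenol ring. Unit A shrinks to a benzamide carrying a three-carbon chain, and the crowded C2–C2' biaryl bond becomes a plain alkene–arene bond. The forward step needs deprotonation at the doubly activated CH2, a cisoid allyl anion geometry, and an amide that acts as the acylating agent in the presence of two benzyl ethers. Both alkene geometries and both positions of the double bond in the 1,3-diarylpropene give the same anion 15, so the preceding step need not deliver a single isomer. The skeletons of 14 and 17 were checked atom by atom against the target numbering and need no correction.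

14 back to 8 and 13: the bond between the alkene terminus and C2' is cut (Heck disconnection). This is the convergent union of the B–C half with the small unit-A precursor. The forward step must arylate the terminal carbon of 13 faster than the double bond of 13 migrates into conjugation.

13 back to 9 and 10 (through 11 and 12): the aryl–CH2 bond is cut. The amide that later serves as the acylating group is also the directing group for ortho-metalation, so the peri O,O pattern of unit A is fixed here. The demands are lithiation ortho to the amide rather than ortho to the methoxy group, and a clean allylation, which is why the lithium species is passed through magnesium.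

8 back to 7 and then 6: the O–benzyl bond on unit B and the C2'–Br bond are cut. In 6 only unit B has a free hydroxyl, and this marks C2' (ortho, with para blocked) for bromination. A symmetrical binaphthol would instead need a statistical mono-bromination with separation of unreacted and dibrominated material, which is the weak point this design removes. The demand is a bromination that selects the free naphthol over three aryl ether rings.

6 back to 4 and 3 (through 5): the C4'–C4'' biaryl bond is cut (Suzuki disconnection). Both partners descend from 3, one benzylated and turned into the boron component, the other used unprotected as the halide, so the product is already desymmetrised. The demand is a cross-coupling that tolerates a free, electron-rich bromonaphthol.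

4 back to 3, 2 and 1: the O–benzyl bond, the C4–Br bond and the O–methyl bond are cut in turn. The demands are para-selective bromination of 2 and clean mono-methylation of 1.

## Other disconnections considered

Alternative 1: The cut removes C1'–C8a' and C4'–C4a', the two bonds joining the benzo ring of unit B to its phenol ring.
- **Forward step:** pyrone A2 already carries unit A at C4, unit C at C6 and the future C1' oxygen at C3. It reacts with aryne A4, released from silyl triflate A3 by CsF, in a [4+2] cycloaddition. Retro-cycloaddition of CO2 gives tribenzyl ether A1, and one hydrogenolysis gives 18.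
- **In its favour:** it is highly convergent. The ortho/para pattern of unit B is written into A2, so no site-selective halogenation of a biaryl is needed, and fluoride is milder than a lithium amide; on these points it is the better plan. Uniform benzyl protection with a one-step deprotection is equal to the chosen plan.
- **Against it:** both partners are unsymmetrical, and only one orientation gives the 8'-methoxy pattern. The electronic bias plausibly points the right way (the aryne carbon remote from the methoxy group is the electrophilic one, and C6 of a 3-alkoxypyrone the more nucleophilic terminus). C6 also carries the bulky naphthyl group, however, so a mixture with the 5'-methoxy isomer must be expected, and the two would be hard to separate.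
- **Comparison:** the chosen plan settles the peri O,O relationship of the ring it builds before ring closure, by directed metalation; here it is left to cycloaddition regiochemistry. A2 needs a C2-functionalised unit A, a C4-functionalised unit C and a multi-step pyrone construction, so it is estimated to be longer than the whole chosen route.

Alternative 2: The cut removes C4''–C4a'' and C2''–C3'' of unit C.
- **Forward step:** [Cp*RhCl2]2 with AgSbF6 (trivalent rhodium) performs carbonyl-directed C–H activation at the single free ortho position of sulfoxonium ylide A6. Alkyne A7 inserts with its aryl carbon bonding to the arene, a rhodium carbene forms at the ylide carbon with loss of dimethyl sulfoxide, and migratory insertion and tautomerisation give silylated naphthol A5. Protodesilylation and hydrogenolysis follow.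
- **In its favour:** the step is catalytic and needs no organolithium, so its functional-group tolerance is better. A6 is one step from a 2-methoxybenzoate. The peri pattern is encoded in a 2-methoxybenzoyl unit, which is equal to the chosen plan.
- **Against it:** the regiochemistry depends on the silyl group steering the insertion of a very bulky aryl alkyne. A5 must hold a trimethylsilyl group beside a peri-hindered biaryl axis, and the alkynyl–silicon bond is at risk under cationic silver and rhodium conditions.
- **Comparison:** A7 presupposes the A–B biaryl, so the C2–C2' bond between two oxygen-flanked carbons must be made by aryl–aryl coupling; the chosen plan avoids exactly that. Two steps follow the key step instead of one, and the route to A7 (biaryl coupling, C4' halogenation, alkynylation) is estimated to be longer.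

Alternative 3: The cut removes the C3''=C4'' bond of unit C.
- **Forward step:** the second-generation Hoveyda–Grubbs catalyst closes the allyl ketone of diene A9 onto its 1,1-diarylethene with loss of ethene. The resulting naphthalenone A10 enolises to naphthol A8, and hydrogenolysis gives 18.
- **In its favour:** conditions are neutral and compatible with acidic groups, which is better than the chosen plan. There is no regiochemical question at ring closure, and the aromatisation driving force from a naphthalen-1(2H)-one is the same; both points are equal to the chosen plan.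
- **Against it:** a 1,1-diarylethene bearing two ortho-substituted aryl groups is a poor metathesis partner, and the closure creates a trisubstituted alkene at a congested biaryl junction. The β,γ-unsaturated ketone of A9 can slip into conjugation, on base, silica or ruthenium hydrides, after which the six-membered closure is no longer possible.
- **Comparison:** the chosen ring closure is a polar acylation of a stabilised carbanion and is less sensitive to steric crowding at the reacting alkene. A9 needs the A–B biaryl, an allyl ketone and a diarylethene, so it is estimated to be longer.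

Key step: step 9

Assumption: N,N-diethyl-2-methoxybenzamide (9) is taken as purchasable; it is otherwise one amidation from 2-methoxybenzoyl chloride.

Remark: the target carries no stereodescriptor, so the biaryl axes are treated as configurationally labile and no stereocontrol is planned.

## Route

Step 1
Reactants: 1 naphthalene-1,8-diol
Product: 2 8-methoxynaphthalen-1-ol
Conditions: MeI (1.05 equiv), K2CO3 (1.1 equiv), acetone, reflux
Reagents that add atoms: iodomethane, CI
Why: Williamson mono-O-methylation; the first phenol of 1 is unusually acidic because its anion is held by the peri hydrogen bond, whereas the remaining OH of 2 is locked in a hydrogen bond to the new methoxy oxygen and reacts far more slowly, so one equivalent of iodomethane should stop at the mono-ether.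

Step 2
Reactants: 2 8-methoxynaphthalen-1-ol
Product: 3 4-bromo-8-methoxynaphthalen-1-ol
Conditions: NBS (1.0 equiv), MeCN, −20 → 0 °C, dark
Reagents that add atoms: N-bromosuccinimide, O=C1CCC(=O)N1Br
Why: Electrophilic aromatic bromination with N-bromosuccinimide in acetonitrile is para-selective for 1-naphthols; the free hydroxyl activates C4 more strongly than the methoxy group activates C5 or C7, and low temperature with exactly one equivalent limits 2-bromo and dibromo by-products.

Step 3
Reactants: 3 4-bromo-8-methoxynaphthalen-1-ol
Product: 4 1-(benzyloxy)-4-bromo-8-methoxynaphthalene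
Conditions: BnBr, K2CO3, DMF, 50 °C
Reagents that add atoms: benzyl bromide, BrCc1ccccc1
Why: Williamson ether synthesis; warming in DMF overcomes the lower nucleophilicity of the peri-hydrogen-bonded naphthol, and the aryl bromide is inert to carbonate.

Step 4
Reactants: 4 1-(benzyloxy)-4-bromo-8-methoxynaphthalene; 3 4-bromo-8-methoxynaphthalen-1-ol
Product: 6 4-[4-(benzyloxy)-5-methoxynaphthalen-1-yl]-8-methoxynaphthalen-1-ol, via pinacol boronate 5 (not isolated)
Conditions: B2pin2 (1.0 equiv), KOAc, Pd2(dba)3 (2 mol %), XPhos (8 mol %), 1,4-dioxane, 100 °C; then 3 (0.9 equiv), aq. K3PO4, 100 °C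
Reagents that add atoms: none
Why: One-pot Miyaura borylation and Suzuki–Miyaura coupling on zerovalent palladium with a bulky biarylphosphine: 4 is converted into boronate 5 with acetate as base, then aqueous phosphate activates 5 for transmetalation while 3 undergoes oxidative addition as its naphtholate. Using 3 unprotected leaves a single free hydroxyl in 6, which marks unit B for step 5; a 1,1'-binaphthyl bond with only hydrogens at the ortho and peri positions is within the normal scope of this coupling.

Step 5
Reactants: 6 4-[4-(benzyloxy)-5-methoxynaphthalen-1-yl]-8-methoxynaphthalen-1-ol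
Product: 7 4-[4-(benzyloxy)-5-methoxynaphthalen-1-yl]-2-bromo-8-methoxynaphthalen-1-ol
Conditions: NBS (1.0 equiv), i-Pr2NH (10 mol %), CH2Cl2, −78 → 0 °C
Reagents that add atoms: N-bromosuccinimide, O=C1CCC(=O)N1Br
Why: Amine-catalysed ortho-bromination of a phenol, in which the N-bromoamine is delivered through hydrogen bonding to the OH; C4' is blocked, so C2' is the only activated position of the free naphthol, and the benzyl and methyl ether rings should be much less reactive at low temperature.

Step 6
Reactants: 7 4-[4-(benzyloxy)-5-methoxynaphthalen-1-yl]-2-bromo-8-methoxynaphthalen-1-ol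
Product: 8 1-(benzyloxy)-4-[4-(benzyloxy)-5-methoxynaphthalen-1-yl]-2-bromo-8-methoxynaphthalene
Conditions: BnBr, K2CO3, DMF, 60 °C
Reagents that add atoms: benzyl bromide, BrCc1ccccc1
Why: Williamson benzylation of the ortho-bromonaphthol, which is more acidic than 3; it removes the last acidic proton before the palladium and lithium amide steps and gives units B and C the same protecting group for a single final deprotection.

Step 7
Reactants: 9 N,N-diethyl-2-methoxybenzamide; 10 allyl bromide
Product: 13 N,N-diethyl-2-methoxy-6-(prop-2-en-1-yl)benzamide, via aryllithium 11 (not isolated), via arylmagnesium bromide 12 (not isolated)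
Conditions: s-BuLi, TMEDA, THF, −78 °C; MgBr2·OEt2, −78 → −20 °C; then 10, → rt
Reagents that add atoms: none
Why: Directed ortho-metalation: the tertiary amide outranks the methoxy group as directing group, so sec-butyllithium with TMEDA removes the only hydrogen ortho to the amide (C6) to give 11. Transmetalation to arylmagnesium bromide 12 suppresses halogen–metal exchange and elimination, and 12 is then allylated by 10.

Step 8
Reactants: 8 1-(benzyloxy)-4-[4-(benzyloxy)-5-methoxynaphthalen-1-yl]-2-bromo-8-methoxynaphthalene; 13 N,N-diethyl-2-methoxy-6-(prop-2-en-1-yl)benzamide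
Product: 14 N,N-diethyl-2-methoxy-6-[(2E)-3-{1-(benzyloxy)-4-[4-(benzyloxy)-5-methoxynaphthalen-1-yl]-8-methoxynaphthalen-2-yl}prop-2-en-1-yl]benzamide
Conditions: Pd(OAc)2 (5 mol %), P(o-tol)3 (12 mol %), K2CO3, DMF, 100 °C; 13 in excess (1.5 equiv)
Reagents that add atoms: none
Why: Mizoroki–Heck reaction: oxidative addition of 8 to zerovalent palladium (formed from Pd(OAc)2 and the phosphine), insertion of the terminal alkene of 13 with the aryl group going to the unsubstituted carbon, and β-hydride elimination towards the new aryl group should give the E-styrene 14. Elimination towards the benzamide side gives the positional alkene isomer, which yields the same allyl anion in step 9, so the isomers need not be separated; the excess of 13 offsets loss by double-bond migration.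

Step 9
Reactants: 14 N,N-diethyl-2-methoxy-6-[(2E)-3-{1-(benzyloxy)-4-[4-(benzyloxy)-5-methoxynaphthalen-1-yl]-8-methoxynaphthalen-2-yl}prop-2-en-1-yl]benzamide
Product: 17 2-{1-(benzyloxy)-4-[4-(benzyloxy)-5-methoxynaphthalen-1-yl]-8-methoxynaphthalen-2-yl}-8-methoxynaphthalen-1-ol, via allyllithium 15 (not isolated), via naphthalen-1(2H)-one 16 (not isolated)
Conditions: LiN(i-Pr)2 (2.5 equiv), THF, −78 °C → rt; then 1 M HCl
Reagents that add atoms: none
Why: LiN(i-Pr)2, pre-coordinated to the amide oxygen, removes a proton from the CH2 group that is both benzylic and allylic, by far the most acidic C–H of 14, to give the 1,3-diarylallyllithium 15. The aryl-bearing terminus of 15 adds to the diethylamide carbonyl and forms the C1–C2 bond; the tetrahedral intermediate expels lithium diethylamide to give naphthalen-1(2H)-one 16, whose C2–H is removed at once, so the lithium naphtholate of 17 persists until the acidic work-up. The closest known reaction type is the base-induced ring closure of N,N-diethyl ortho-allylbenzamides to 1-naphthols. The one ring is closed in a 6-exo-trig mode, the attacked C=O lying outside the forming six-membered ring, and attack through the near terminus would need a four-membered ring, so ring size fixes the regiochemistry of acylation. Closure requires the benzamide ring and the far terminus to be cis about the C3–C4 bond of the allyl unit; allyllithiums of this kind rotate on warming, and irreversible loss of the amide followed by aromatisation drains the reactive rotamer. No stereocentre is created, because C2 of 16 is stereogenic only transiently and becomes planar on enolisation. The step needs deprotonation at the diarylpropene CH2 without metalation of the benzyl ether CH2 groups or of the arene; the much higher acidity of that CH2, an amide base instead of an alkyllithium, and deprotonation at low temperature secure this. The unit-B aryl group stabilises the terminus that becomes C2, and both alkene geometries as well as the positional alkene isomer converge on 15.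

Step 10
Reactants: 17 2-{1-(benzyloxy)-4-[4-(benzyloxy)-5-methoxynaphthalen-1-yl]-8-methoxynaphthalen-2-yl}-8-methoxynaphthalen-1-ol
Product: 18 4-(4-hydroxy-5-methoxynaphthalen-1-yl)-2-(1-hydroxy-8-methoxynaphthalen-2-yl)-8-methoxynaphthalen-1-ol (target)
Conditions: H2 (1 atm), 10% Pd/C, degassed EtOAc–MeOH, rt
Reagents that add atoms: none
Why: Heterogeneous hydrogenolysis of the two aryl benzyl ethers; the conditions are neutral, leave the naphthalene rings and the peri methyl ethers untouched and release only toluene, so the oxidation-prone triol 18 should be obtained without contact with Lewis acids or oxidants.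

## Compound list

1 | naphthalene-1,8-diol (1,8-dihydroxynaphthalene) | Oc1cccc2cccc(O)c12 | starting material
2 | 8-methoxynaphthalen-1-ol | COc1cccc2cccc(O)c12 | intermediate
3 | 4-bromo-8-methoxynaphthalen-1-ol | COc1cccc2c(Br)ccc(O)c12 | intermediate
4 | 1-(benzyloxy)-4-bromo-8-methoxynaphthalene | COc1cccc2c(Br)ccc(OCc3ccccc3)c12 | intermediate
5 | 2-[4-(benzyloxy)-5-methoxynaphthalen-1-yl]-4,4,5,5-tetramethyl-1,3,2-dioxaborolane (formed in the flask) | COc1cccc2c(B3OC(C)(C)C(C)(C)O3)ccc(OCc3ccccc3)c12 | intermediate
6 | 4-[4-(benzyloxy)-5-methoxynaphthalen-1-yl]-8-methoxynaphthalen-1-ol | COc1cccc2c(-c3ccc(OCc4ccccc4)c4c(OC)cccc34)ccc(O)c12 | intermediate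
7 | 4-[4-(benzyloxy)-5-methoxynaphthalen-1-yl]-2-bromo-8-methoxynaphthalen-1-ol | COc1cccc2c(-c3ccc(OCc4ccccc4)c4c(OC)cccc34)cc(Br)c(O)c12 | intermediate
8 | 1-(benzyloxy)-4-[4-(benzyloxy)-5-methoxynaphthalen-1-yl]-2-bromo-8-methoxynaphthalene | COc1cccc2c(-c3ccc(OCc4ccccc4)c4c(OC)cccc34)cc(Br)c(OCc3ccccc3)c12 | intermediate
9 | N,N-diethyl-2-methoxybenzamide | CCN(CC)C(=O)c1ccccc1OC | starting material
10 | allyl bromide (3-bromoprop-1-ene) | C=CCBr | starting material
11 | [2-(diethylcarbamoyl)-3-methoxyphenyl]lithium (formed in the flask) | CCN(CC)C(=O)c1c([Li])cccc1OC | intermediate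
12 | [2-(diethylcarbamoyl)-3-methoxyphenyl]magnesium bromide (formed in the flask) | CCN(CC)C(=O)c1c([Mg]Br)cccc1OC | intermediate
13 | N,N-diethyl-2-methoxy-6-(prop-2-en-1-yl)benzamide | CCN(CC)C(=O)c1c(CC=C)cccc1OC | intermediate
14 | N,N-diethyl-2-methoxy-6-[(2E)-3-{1-(benzyloxy)-4-[4-(benzyloxy)-5-methoxynaphthalen-1-yl]-8-methoxynaphthalen-2-yl}prop-2-en-1-yl]benzamide | CCN(CC)C(=O)c1c(OC)cccc1C/C=C/c1cc(-c2ccc(OCc3ccccc3)c3c(OC)cccc23)c2cccc(OC)c2c1OCc1ccccc1 | intermediate
15 | lithium 1-[2-(diethylcarbamoyl)-3-methoxyphenyl]-3-{1-(benzyloxy)-4-[4-(benzyloxy)-5-methoxynaphthalen-1-yl]-8-methoxynaphthalen-2-yl}prop-2-en-1-ide (delocalised 1,3-diarylallyllithium, geometry labile, formed in the flask) | CCN(CC)C(=O)c1c(OC)cccc1[CH-]C=Cc1cc(-c2ccc(OCc3ccccc3)c3c(OC)cccc23)c2cccc(OC)c2c1OCc1ccccc1.[Li+] | intermediate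
16 | 2-{1-(benzyloxy)-4-[4-(benzyloxy)-5-methoxynaphthalen-1-yl]-8-methoxynaphthalen-2-yl}-8-methoxynaphthalen-1(2H)-one (racemic at C2, transient, formed in the flask) | COc1cccc2C=CC(c3cc(-c4ccc(OCc5ccccc5)c5c(OC)cccc45)c4cccc(OC)c4c3OCc3ccccc3)C(=O)c12 | intermediate
17 | 2-{1-(benzyloxy)-4-[4-(benzyloxy)-5-methoxynaphthalen-1-yl]-8-methoxynaphthalen-2-yl}-8-methoxynaphthalen-1-ol | COc1cccc2ccc(-c3cc(-c4ccc(OCc5ccccc5)c5c(OC)cccc45)c4cccc(OC)c4c3OCc3ccccc3)c(O)c12 | intermediate
18 | 4-(4-hydroxy-5-methoxynaphthalen-1-yl)-2-(1-hydroxy-8-methoxynaphthalen-2-yl)-8-methoxynaphthalen-1-ol | COc1cccc2ccc(-c3cc(-c4ccc(O)c5c(OC)cccc45)c4cccc(OC)c4c3O)c(O)c12 | target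

## Step count and least certain steps

Total: 10 steps. Longest linear sequence: 9 steps (steps 1–6, 8, 9 and 10, from 1); step 7 is the one-step side branch from 9 and 10.

**Step 9 (key step).** The most likely failure is slow or incomplete ring closure. The reacting allyl terminus is stabilised by the naphthyl group and crowded by the neighbouring benzyloxy group, and the amide carbonyl is twisted and shielded by its ortho methoxy group. Prolonged warming then gives time for metalation of a benzyl ether CH2 with [1,2]-Wittig rearrangement, or for oxidative coupling of the anion by traces of air. The fallback replaces the annulation by a biaryl coupling and sets out from 2 and 8. Amine-catalysed ortho-bromination of 2 (NBS, cat. i-Pr2NH, CH2Cl2) gives 2-bromo-8-methoxynaphthalen-1-ol F1. Miyaura borylation of 8 (B2pin2, KOAc, PdCl2(dppf)) gives 2-{1-(benzyloxy)-4-[4-(benzyloxy)-5-methoxynaphthalen-1-yl]-8-methoxynaphthalen-2-yl}-4,4,5,5-tetramethyl-1,3,2-dioxaborolane F2. Suzuki–Miyaura coupling of F1 with F2 (Pd(OAc)2, SPhos, K3PO4, toluene–water) comes back to the route at 17.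

**Step 8.** Two things may go wrong: a palladium hydride may move the double bond of 13 into conjugation with the benzamide ring before insertion, and oxidative addition of the electron-rich ortho-alkoxy bromide 8 may be sluggish. The fallback sets out from 13 and 8 and separates alkene construction from arylation. Cross-metathesis of 13 with vinylboronic acid pinacol ester (second-generation Hoveyda–Grubbs catalyst, CH2Cl2, 40 °C) gives N,N-diethyl-2-methoxy-6-[(2E)-3-(4,4,5,5-tetramethyl-1,3,2-dioxaborolan-2-yl)prop-2-en-1-yl]benzamide F3. Suzuki–Miyaura coupling of F3 with 8 (Pd(OAc)2, SPhos, K3PO4) comes back at 14.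

**Step 4.** Oxidative addition into the naphtholate form of 3 may be slow, which leaves time for protodeboronation of 5 and for homocoupling. The fallback sets out from 2 and gives up the differentiated coupling. Oxidative para–para dimerisation of 2 (FeCl3 on silica, then Na2S2O4 to reduce any over-oxidised binaphthylidene-dione) gives 5,5'-dimethoxy-[1,1'-binaphthalene]-4,4'-diol F4. Mono ortho-bromination (NBS, one equivalent, cat. i-Pr2NH) with chromatographic removal of unreacted and dibrominated material gives 3-bromo-5,5'-dimethoxy-[1,1'-binaphthalene]-4,4'-diol F5. Double benzylation (BnBr, K2CO3, DMF) comes back at 8. This bypasses steps 3 to 6 at the price of one statistical step.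

**Step 5.** Site selectivity may be lost through competing bromination of the benzyl ether ring of unit C, or the electron-rich naphthol may be oxidised by N-bromosuccinimide. The fallback sets out from 6 and 10 and replaces electrophilic substitution by a sigmatropic shift that can only reach C2'.
- O-Allylation of 6 with 10 (K2CO3, DMF) gives 1-(allyloxy)-4-[4-(benzyloxy)-5-methoxynaphthalen-1-yl]-8-methoxynaphthalene F6.
- Aromatic Claisen rearrangement (N,N-diethylaniline, 180 °C) gives 2-allyl-4-[4-(benzyloxy)-5-methoxynaphthalen-1-yl]-8-methoxynaphthalen-1-ol F7.
- Benzylation gives 2-allyl-1-(benzyloxy)-4-[4-(benzyloxy)-5-methoxynaphthalen-1-yl]-8-methoxynaphthalene F8.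
- Quenching aryllithium 11 with I2 gives N,N-diethyl-2-iodo-6-methoxybenzamide F9.
- Heck coupling of F8 with F9 (Pd(OAc)2, P(o-tol)3, K2CO3, DMF) gives N,N-diethyl-2-methoxy-6-[(1E)-3-{1-(benzyloxy)-4-[4-(benzyloxy)-5-methoxynaphthalen-1-yl]-8-methoxynaphthalen-2-yl}prop-1-en-1-yl]benzamide F10, the positional alkene isomer of 14.
- Under the conditions of step 9, F10 is deprotonated to the same allyllithium, so the fallback comes back to the route at 15.

## Further compounds

F1 | step 9 | 2-bromo-8-methoxynaphthalen-1-ol | COc1cccc2ccc(Br)c(O)c12
F2 | step 9 | 2-{1-(benzyloxy)-4-[4-(benzyloxy)-5-methoxynaphthalen-1-yl]-8-methoxynaphthalen-2-yl}-4,4,5,5-tetramethyl-1,3,2-dioxaborolane | COc1cccc2c(-c3ccc(OCc4ccccc4)c4c(OC)cccc34)cc(B3OC(C)(C)C(C)(C)O3)c(OCc3ccccc3)c12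
F3 | step 8 | N,N-diethyl-2-methoxy-6-[(2E)-3-(4,4,5,5-tetramethyl-1,3,2-dioxaborolan-2-yl)prop-2-en-1-yl]benzamide | CCN(CC)C(=O)c1c(OC)cccc1C/C=C/B1OC(C)(C)C(C)(C)O1
F4 | step 4 | 5,5'-dimethoxy-[1,1'-binaphthalene]-4,4'-diol | COc1cccc2c(-c3ccc(O)c4c(OC)cccc34)ccc(O)c12
F5 | step 4 | 3-bromo-5,5'-dimethoxy-[1,1'-binaphthalene]-4,4'-diol | COc1cccc2c(-c3ccc(O)c4c(OC)cccc34)cc(Br)c(O)c12
F6 | step 5 | 1-(allyloxy)-4-[4-(benzyloxy)-5-methoxynaphthalen-1-yl]-8-methoxynaphthalene | COc1cccc2c(-c3ccc(OCc4ccccc4)c4c(OC)cccc34)ccc(OCC=C)c12
F7 | step 5 | 2-allyl-4-[4-(benzyloxy)-5-methoxynaphthalen-1-yl]-8-methoxynaphthalen-1-ol | COc1cccc2c(-c3ccc(OCc4ccccc4)c4c(OC)cccc34)cc(CC=C)c(O)c12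
F8 | step 5 | 2-allyl-1-(benzyloxy)-4-[4-(benzyloxy)-5-methoxynaphthalen-1-yl]-8-methoxynaphthalene | COc1cccc2c(-c3ccc(OCc4ccccc4)c4c(OC)cccc34)cc(CC=C)c(OCc3ccccc3)c12
F9 | step 5 | N,N-diethyl-2-iodo-6-methoxybenzamide | CCN(CC)C(=O)c1c(I)cccc1OC
F10 | step 5 | N,N-diethyl-2-methoxy-6-[(1E)-3-{1-(benzyloxy)-4-[4-(benzyloxy)-5-methoxynaphthalen-1-yl]-8-methoxynaphthalen-2-yl}prop-1-en-1-yl]benzamide | CCN(CC)C(=O)c1c(OC)cccc1/C=C/Cc1cc(-c2ccc(OCc3ccccc3)c3c(OC)cccc23)c2cccc(OC)c2c1OCc1ccccc1
A1 | alternative 1 | 1-(benzyloxy)-4-[4-(benzyloxy)-5-methoxynaphthalen-1-yl]-2-[1-(benzyloxy)-8-methoxynaphthalen-2-yl]-8-methoxynaphthalene (tribenzyl ether of the target) | COc1cccc2ccc(-c3cc(-c4ccc(OCc5ccccc5)c5c(OC)cccc45)c4cccc(OC)c4c3OCc3ccccc3)c(OCc3ccccc3)c12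
A2 | alternative 1 | 3-(benzyloxy)-4-[1-(benzyloxy)-8-methoxynaphthalen-2-yl]-6-[4-(benzyloxy)-5-methoxynaphthalen-1-yl]-2H-pyran-2-one | O=C1OC(-c2ccc(OCc3ccccc3)c3c(OC)cccc23)=CC(-c2ccc3cccc(OC)c3c2OCc2ccccc2)=C1OCc1ccccc1
A3 | alternative 1 | 3-methoxy-2-(trimethylsilyl)phenyl trifluoromethanesulfonate | COc1cccc(OS(=O)(=O)C(F)(F)F)c1[Si](C)(C)C
A4 | alternative 1 | 3-methoxybenzyne | COC1=CC=CC#C1
A5 | alternative 2 | 4-{4-(benzyloxy)-3-[1-(benzyloxy)-8-methoxynaphthalen-2-yl]-5-methoxynaphthalen-1-yl}-8-methoxy-3-(trimethylsilyl)naphthalen-1-ol | COc1cccc2c(-c3cc(-c4ccc5cccc(OC)c5c4OCc4ccccc4)c(OCc4ccccc4)c4c(OC)cccc34)c([Si](C)(C)C)cc(O)c12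
A6 | alternative 2 | dimethylsulfoxonium 2-(2-methoxyphenyl)-2-oxoethylide | COc1ccccc1C(=O)C=S(C)(C)=O
A7 | alternative 2 | ({4-(benzyloxy)-3-[1-(benzyloxy)-8-methoxynaphthalen-2-yl]-5-methoxynaphthalen-1-yl}ethynyl)trimethylsilane | C[Si](C)(C)C#Cc1cc(-c2ccc3cccc(OC)c3c2OCc2ccccc2)c(OCc2ccccc2)c2c(OC)cccc12
A8 | alternative 3 | 4-{4-(benzyloxy)-3-[1-(benzyloxy)-8-methoxynaphthalen-2-yl]-5-methoxynaphthalen-1-yl}-8-methoxynaphthalen-1-ol | COc1cccc2c(-c3cc(-c4ccc5cccc(OC)c5c4OCc4ccccc4)c(OCc4ccccc4)c4c(OC)cccc34)ccc(O)c12
A9 | alternative 3 | 1-[2-(1-{4-(benzyloxy)-3-[1-(benzyloxy)-8-methoxynaphthalen-2-yl]-5-methoxynaphthalen-1-yl}ethenyl)-6-methoxyphenyl]but-3-en-1-one | C=CCC(=O)c1c(OC)cccc1C(=C)c1cc(-c2ccc3cccc(OC)c3c2OCc2ccccc2)c(OCc2ccccc2)c2c(OC)cccc12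
A10 | alternative 3 | 4-{4-(benzyloxy)-3-[1-(benzyloxy)-8-methoxynaphthalen-2-yl]-5-methoxynaphthalen-1-yl}-8-methoxynaphthalen-1(2H)-one | COc1cccc2C(-c3cc(-c4ccc5cccc(OC)c5c4OCc4ccccc4)c(OCc4ccccc4)c4c(OC)cccc34)=CCC(=O)c12
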